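The numbers in the tables are calculated from invented constants; noise was put on by code.

Start with an easy division, because the next run is either elm or ash and the choice hangs on one number.

| flask | starting material | coupling partner | free catalyst | remark | time |
|---|---|---|---|---|---|
| west | 0.86 M | 0.95 M | 1.2 mM | run made earlier |  |
| east | 2.2 M | 0.95 M | 1.2 mM | run made earlier |  |
| south-west | 1 M | 0.52 M | 1.2 mM | run made earlier |  |
| elm | 3.0 M | 0.300 M | 1.2 mM |  | 10 h |
| ash | 1.0 M | 0.950 M | 1.2 mM |  | 2.5 h |

| west: time / min | west: product / % | east: time / min | east: product / % | south-west: time / min | south-west: product / % |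
|---|---|---|---|---|---|
| 6.00 | 1.0 | 6.00 | 0.4 | 10.0 | 0.2 |
| 15.0 | 3.3 | 15.0 | 1.3 | 25.0 | 2.5 |
| 30.0 | 5.4 | 30.0 | 2.4 | 50.0 | 5.5 |
| 80.0 | 14.0 | 80.0 | 6.5 | 80.0 | 8.7 |

(standard deviation of a reading: 0.5 percentage points)

* the winner by amount of product, in percent of the starting material charged; "neither" if no more than 2 percentage points parts them (elm / ash / neither)
* how much product is there at the end, in percent of the starting material charged: elm
* how much product is there at the end, in percent of the starting material charged: ash

- the numbers in the tables scatter with a standard deviation of 0.5 percentage points

Take the product of the west run at 80.0 min, in molar, and divide it by the time and by the catalyst charged. This gives N = 1.25 min⁻¹, the turnover frequency, moles of product per mole of catalyst charged per minute. The west reading at 30.0 min gives 1.29 min⁻¹, so the west line runs straight within the scatter. In the east run, 2.56 times the starting material reads N = 1.49 min⁻¹, so the small step from west to ash in starting material should move N little.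

For ash, N times the catalyst charge and 2.5 h, divided by the 1.0 M of starting material, gives 22.6%. Take that as slightly high: the south-west run, at 1 M of starting material and 0.52 M of coupling partner, reads N = 0.906 min⁻¹, lower than west, and the partner in ash will fall as it is used.

Elm needs no rate. If you take one coupling partner per product, its 0.300 M of partner is the limiting reagent and allows at most 10.0% of the starting material charged. Your figure for ash is 22.6%, the ceiling for elm is 10.0% and the margin is 2 points, so charge ash. For elm you commit to nothing closer than the ceiling, whereas the forecast names a figure: 9% for elm, 22% for ash, winner ash, with the words “Ash wins, assuming the catalyst survives”.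

The flasks give 21.6% for ash and 8.42% for elm, so ash wins.

    starting material + free catalyst ⇌ catalyst intermediate A (K = 52.0 M⁻¹, k = 8.20 M⁻¹ min⁻¹)
    coupling partner + catalyst intermediate A ⇌ catalyst intermediate B (K = 1.30 M⁻¹, k = 4.20 M⁻¹ min⁻¹)
    catalyst intermediate B → catalyst intermediate C (k = 7.20 min⁻¹)
    catalyst intermediate C ⇌ free catalyst + product (K = 1.50 M, k = 8.10 min⁻¹)

Ash holds 11.3% product at 1.25 h and twice that, 21.6%, at 2.50 h, so its line stays nearly straight, and the figure reckoned from N stands 1.00 point above the ash result. Put N to use once more on the neighbour of ash charged with 0.0020 M of free catalyst: it reckons 37.5%, and that flask gives 33.7%.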